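**Plan**

- Retrosynthesis: the C1=C2 enol ether goes back to a C1 methyl ketal and the ylidene butenolide to a furan. Then the C8 and C13 esters, C10–C14 (methyl addition), C8–C9 (macro-aldol), C1–C10 (acylation of a lithiated dihydrofuran) and C5–C6 (epoxide opening by a furyl metal) are cut.
- Enabling feature: the lactone atoms O, C6, C7, C11 and C12 are a furan ring once C12 bears silicon instead of its oxo group and C5 is CH2. The strained C5=C6 enol lactone can therefore stay latent until every other bond is in place.
- Forward order: a linalool-derived epoxide and a silylfuran from the furan diester are joined at C5–C6. The oxolane closes as a lactol and becomes the 2-acetyl dihydrofuran. The ten-membered ring closes at C8–C9, methyl goes on C10 and methanol on C1, the esters follow, then furan to butenolide, and the enol ether last.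
- Stereochemistry: C4 comes from (S)-linalool. C10 is set by methyl addition to the macrocyclic ketone on the face away from the bridge, and C8 by a hydroxyl-directed 1,3-syn reduction. The C1 ketal centre and the C5=C6 geometry are imposed by the bicycle.

Key step: step 24

Remark (numbering): germacrane numbers are used throughout: C1(=C2)–C3–C4(CH3-15, oxygen bridge to C1)–C5–C6–C7–C8–C9–C10(CH3-14), with the lactone or furan O–C6–C7=C11–C12 and C13 on C11. In the names of 12–17, "furyl" means 4-(tert-butyldimethylsilyloxymethyl)-3-(triethylsilyloxymethyl)-5-(trimethylsilyl)furan-2-yl.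

Assumption: step 16 is taken to give both C8 epimers. They are carried together because C8 becomes trigonal again in step 18 and is set in step 21, so C8 is left undefined in 20 and 21.

**Route**

Step 1
Reactants: 1 (S)-linalool
Product: 2 (4S)-4-methylhex-5-ene-1,4-diol
Conditions: O3 (1 equiv), CH2Cl2/MeOH, −78 °C; then NaBH4, −78 °C to rt
Reagents that add atoms: ozone, [O-][O+]=O
Why: Ozonolysis with reductive work-up should cleave only the electron-rich trisubstituted alkene, and borohydride reduces the resulting aldehyde (lactol) to the primary alcohol; the carbinol carbon C4 is not touched and keeps the configuration of 1.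

Step 2
Reactants: 2 (4S)-4-methylhex-5-ene-1,4-diol
Product: 3 (4S)-4-hydroxy-4-methylhex-5-enyl pivalate
Conditions: t-BuCOCl, pyridine, CH2Cl2, 0 °C
Reagents that add atoms: pivaloyl chloride, CC(C)(C)C(=O)Cl
Why: Pyridine-mediated acylation is fast at the primary hydroxyl and does not occur at the tertiary one, so a single ester should form.

Step 3
Reactants: 3 (4S)-4-hydroxy-4-methylhex-5-enyl pivalate
Product: 4 (4S)-4,5-dihydroxy-4-methylpentyl pivalate
Conditions: O3, CH2Cl2/MeOH, −78 °C; then NaBH4, −78 °C to 0 °C
Reagents that add atoms: ozone, [O-][O+]=O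
Why: Ozonolysis of the vinyl group with borohydride work-up gives the 1,2-diol with C5 as CH2OH; the pivalate survives borohydride at low temperature and C4 is again untouched.

Step 4
Reactants: 4 (4S)-4,5-dihydroxy-4-methylpentyl pivalate
Product: 6 3-[(2S)-2-methyloxiran-2-yl]propyl pivalate, via primary tosylate 5 (not isolated)
Conditions: TsCl, Et3N, Bu2SnO (cat.), CH2Cl2, rt; then K2CO3, MeOH, 0 °C
Reagents that add atoms: none
Why: Tin-catalysed monosulfonylation of the primary hydroxyl of the 1,2-diol and base-induced 3-exo-tet Williamson closure give the epoxide; the C4–O bond is never broken, so C4 keeps its configuration.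

Step 5
Reactants: 7 diethyl furan-3,4-dicarboxylate
Product: 8 diethyl 2-(trimethylsilyl)furan-3,4-dicarboxylate
Conditions: LiN(i-Pr)2 (1.1 equiv) added to 7 and Me3SiCl, THF, −78 °C
Reagents that add atoms: chlorotrimethylsilane, C[Si](C)(C)Cl
Why: Directed ortho-metalation with in situ silyl trapping removes the acidic furan α-hydrogen next to an ester and silylates the anion before it can attack a second ester; the substrate is symmetric, so only one monosilyl product is possible.

Step 6
Reactants: 8 diethyl 2-(trimethylsilyl)furan-3,4-dicarboxylate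
Product: 9 [2-(trimethylsilyl)furan-3,4-diyl]dimethanol
Conditions: LiAlH4, Et2O, 0 °C
Reagents that add atoms: none
Why: Hydride reduction converts both esters into primary alcohols, and the aryl C–Si bond is inert to LiAlH4.

Step 7
Reactants: 9 [2-(trimethylsilyl)furan-3,4-diyl]dimethanol
Product: 10 {4-[(triethylsilyloxy)methyl]-2-(trimethylsilyl)furan-3-yl}methanol
Conditions: Et3SiCl (1.0 equiv), imidazole, CH2Cl2, −78 °C to −30 °C
Reagents that add atoms: chlorotriethylsilane, CC[Si](CC)(CC)Cl
Why: Sterically controlled monosilylation: the hydroxymethyl group flanked by C–SiMe3 is shielded, so one equivalent of silyl chloride at low temperature should take the other one, and any regioisomer or bis-ether is separable.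

Step 8
Reactants: 10 {4-[(triethylsilyloxy)methyl]-2-(trimethylsilyl)furan-3-yl}methanol
Product: 11 3-[(tert-butyldimethylsilyloxy)methyl]-4-[(triethylsilyloxy)methyl]-2-(trimethylsilyl)furan
Conditions: t-BuMe2SiCl, imidazole, DMF, rt
Reagents that add atoms: tert-butyldimethylsilyl chloride, CC(C)(C)[Si](C)(C)Cl
Why: Imidazole-promoted silylation protects the remaining, more hindered primary alcohol (the future C13 oxygen) with a group that outlasts the triethylsilyl ether.

Step 9
Reactants: 11 3-[(tert-butyldimethylsilyloxy)methyl]-4-[(triethylsilyloxy)methyl]-2-(trimethylsilyl)furan; 6 3-[(2S)-2-methyloxiran-2-yl]propyl pivalate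
Product: 12 (4S)-5-furyl-4-hydroxy-4-methylpentyl pivalate
Conditions: 11, s-BuLi, THF, −78 °C; MgBr2·OEt2; CuI (10 mol%), then 6, −40 °C to 0 °C
Reagents that add atoms: none
Why: Lithiation of the only free furan position, transmetalation to the Grignard reagent and copper-catalysed SN2 opening of the 2,2-disubstituted epoxide at its CH2 terminus form C5–C6; the pivalate tolerates the arylmagnesium species at low temperature, and C4 keeps its configuration because its C–O bond is not broken.

Step 10
Reactants: 12 (4S)-5-furyl-4-hydroxy-4-methylpentyl pivalate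
Product: 13 (4S)-5-furyl-4-methylpentane-1,4-diol
Conditions: i-Bu2AlH (3 equiv), CH2Cl2, −78 °C; Rochelle salt work-up
Reagents that add atoms: none
Why: Reductive cleavage of the pivalate by the aluminium hydride leaves the silyl ethers, the C–Si bond and the tertiary alcohol untouched.

Step 11
Reactants: 13 (4S)-5-furyl-4-methylpentane-1,4-diol
Product: 14 (5S)-5-(furylmethyl)-5-methyloxolan-2-ol (lactol; both anomers)
Conditions: SO3·pyridine, DMSO, i-Pr2NEt, CH2Cl2, 0 °C
Reagents that add atoms: none
Why: Parikh–Doering oxidation of the primary alcohol gives the aldehyde, which the tertiary hydroxyl captures as the five-membered lactol (oxolane ring O–C1 closed; the anomeric centre is of no consequence), and activated dimethyl sulfoxide does not attack the triethylsilyl ether.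

Step 12
Reactants: 14 (5S)-5-(furylmethyl)-5-methyloxolan-2-ol
Product: 15 (2S)-2-(furylmethyl)-2-methyl-2,3-dihydrofuran
Conditions: MsCl, Et3N, THF, −40 °C to reflux
Reagents that add atoms: none
Why: Mesylation of the anomeric hydroxyl and amine-induced elimination through the oxocarbenium ion give the cyclic enol ether C1=C2, the usual lactol-to-dihydrofuran dehydration.

Step 13
Reactants: 15 (2S)-2-(furylmethyl)-2-methyl-2,3-dihydrofuran; 16 N-methoxy-N-methylacetamide
Product: 17 1-[(5S)-5-(furylmethyl)-5-methyl-4,5-dihydrofuran-2-yl]ethanone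
Conditions: 15, t-BuLi, THF, −78 °C to 0 °C; then 16, −78 °C to 0 °C
Reagents that add atoms: none
Why: α-Lithiation of the cyclic enol ether at the vinylic carbon next to oxygen followed by Weinreb ketone synthesis forms C1–C10, the chelated tetrahedral adduct preventing a second addition.

Step 14
Reactants: 17 1-[(5S)-5-(furylmethyl)-5-methyl-4,5-dihydrofuran-2-yl]ethanone
Product: 18 1-[(5S)-5-{[4-(tert-butyldimethylsilyloxymethyl)-3-(hydroxymethyl)-5-(trimethylsilyl)furan-2-yl]methyl}-5-methyl-4,5-dihydrofuran-2-yl]ethanone
Conditions: PPTS (cat.), MeOH/CH2Cl2, 0 °C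
Reagents that add atoms: none
Why: Acid-catalysed methanolysis removes the primary triethylsilyl ether far faster than the tert-butyldimethylsilyl ether, and the enol ether is deactivated toward protonation by conjugation with the ketone.

Step 15
Reactants: 18 the C8 alcohol just described
Product: 19 2-{[(2S)-5-acetyl-2-methyl-2,3-dihydrofuran-2-yl]methyl}-4-(tert-butyldimethylsilyloxymethyl)-5-(trimethylsilyl)furan-3-carbaldehyde
Conditions: MnO2, CH2Cl2, rt
Reagents that add atoms: none
Why: MnO2 oxidises the furylic (benzylic-type) primary alcohol to the aldehyde under neutral conditions that leave the enone and the silyl groups alone.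

Step 16
Reactants: 19 the keto aldehyde just described
Product: 20 macrocyclic aldol (ring C1–C10 closed at C8–C9; 8-hydroxy; 10-oxo; C1=C2; furan fused at C6/C7; 12-SiMe3; 13-OTBS; both C8 epimers)
Conditions: slow addition of 19 to LiN(SiMe3)2 (1.5 equiv), THF, −78 °C, final 2 mM; AcOH quench at −78 °C
Reagents that add atoms: none
Why: Intramolecular (macro) aldol addition: the acetyl methyl group is the only enolisable position and the aldehyde cannot enolise, so kinetic deprotonation under high dilution should give a single mode of ring closure (ten-membered carbocycle), held as the chelated lithium aldolate until the cold quench; C8 is not controlled and need not be.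

Step 17
Reactants: 20 macrocyclic aldol
Product: 21 (4S,10R)-8,10-diol (10-methyl carbinol; C1=C2 enol ether; 12-SiMe3; 13-OTBS; both C8 epimers)
Conditions: MeMgBr (3 equiv), THF, −78 °C; aqueous NaHCO3
Reagents that add atoms: methylmagnesium bromide, C[Mg]Br
Why: Grignard 1,2-addition to the ketone: the short C5–C9 bridge should hold C9 below the dihydrofuran plane on the ring-oxygen side and turn the carbonyl oxygen toward C2, so methyl attacks the exposed face away from the bridge and places the C10 hydroxyl and methyl as in the target.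

Step 18
Reactants: 21 (4S,10R)-8,10-diol
Product: 22 (4S,10R)-10-hydroxy-8-ketone (C1=C2 enol ether; 12-SiMe3; 13-OTBS)
Conditions: Dess–Martin periodinane, pyridine, CH2Cl2, 0 °C
Reagents that add atoms: none
Why: Dess–Martin oxidation converts both C8 epimers of the secondary carbinol into one ketone, the tertiary alcohol cannot be oxidised, and pyridine buffers the acetic acid that would otherwise attack the enol ether.

Step 19
Reactants: 22 (4S,10R)-10-hydroxy-8-ketone
Product: 23 (1R,4S,10R)-1-methoxy ketal (8-oxo; 10-OH; 13-OH; 12-SiMe3)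
Conditions: camphorsulfonic acid (cat.), MeOH, 0 °C to rt
Reagents that add atoms: methanol, CO
Why: Acid-catalysed Markovnikov addition of methanol to the enol ether (protonation at C2, oxocarbenium ion at C1) gives the mixed ketal, whose configuration is fixed because C10 and C5 must stay cis on the oxolane to span the ring, and the same acid methanolyses the primary silyl ether.

Step 20
Reactants: 23 (1R,4S,10R)-1-methoxy ketal
Product: 24 13-acetate of 23
Conditions: Ac2O, pyridine, CH2Cl2, 0 °C
Reagents that add atoms: acetic anhydride, CC(=O)OC(C)=O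
Why: Pyridine-mediated acetylation takes the primary hydroxyl only, the tertiary C10 hydroxyl being inert under these conditions.

Step 21
Reactants: 24 13-acetate of 23
Product: 25 (1R,4S,8S,10R)-8,10-syn-diol (1-OMe ketal; 13-OAc; 12-SiMe3)
Conditions: Et2BOMe, THF/MeOH, −78 °C; NaBH4; AcOH, then MeOH co-evaporation
Reagents that add atoms: none
Why: Narasaka–Prasad reduction: the C10 hydroxyl and the C8 ketone are tied in a six-membered boron chelate, and external hydride adds to it to give the 1,3-syn diol, which sets C8 relative to C10.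

Step 22
Reactants: 25 (1R,4S,8S,10R)-8,10-syn-diol
Product: 26 8-methacrylate of 25 (10-OH free)
Conditions: methacrylic anhydride, Et3N, DMAP, CH2Cl2, rt
Reagents that add atoms: methacrylic anhydride, C=C(C)C(=O)OC(=O)C(C)=C
Why: DMAP-catalysed acyl transfer esterifies the secondary C8 hydroxyl, and the hindered tertiary C10 hydroxyl is left free.

Step 23
Reactants: 26 8-methacrylate of 25
Product: 27 10-O-trimethylsilyl ether of 26 (furan-fused macrocycle; 12-SiMe3; 1-OMe ketal; 8-methacrylate; 13-acetate)
Conditions: N-(trimethylsilyl)imidazole, CH2Cl2, rt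
Reagents that add atoms: N-(trimethylsilyl)imidazole, C[Si](C)(C)n1ccnc1
Why: N-Silylimidazole silylates even hindered tertiary alcohols under neutral conditions that spare the ketal and the silylfuran, and the ether keeps the C10 oxygen from adding across the ring to C6 in the next step.

Step 24
Reactants: 27 10-O-trimethylsilyl ether of 26
Product: 32 C1 methyl ketal of the 10-O-trimethylsilyl target (ylidene butenolide in place), via endoperoxide 28 (not isolated), via silyl ester 29 (not isolated), via hydroxybutenolide 30 (not isolated), via acetoxybutenolide 31 (not isolated)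
Conditions: O2, hν (visible), tetraphenylporphyrin (cat.), CH2Cl2, −78 °C; H2O/THF, 0 °C, concentrate; then Ac2O, pyridine, 0 °C to rt
Reagents that add atoms: oxygen, O=O
Why: Singlet oxygen adds across C6 and C12 of the furan in a (4+2) cycloaddition to give endoperoxide 28, and the C12–Si bond then shifts to the neighbouring peroxide oxygen with O–O cleavage (a 1,2-silyl migration akin to a Baeyer–Villiger shift), which opens the bicycle to silyl 4-oxo-2-enoate 29 and puts the carbonyl at C12. Hydrolysis of the silyl ester lets the carboxyl add to the C6 ketone (5-exo-trig closure of the butenolide ring) to give 30, and acetylation to 31 followed by loss of acetic acid toward C5, the only neighbour of C6 that carries hydrogen, creates C5=C6. The closest known reaction type is the sensitised photooxygenation of 2-trialkylsilylfurans to γ-hydroxybutenolides, combined with the dehydration of γ-hydroxybutenolides to γ-ylidene butenolides. No new stereocentre remains, since C6 of 30 and 31 becomes trigonal, and the alkene geometry is dictated by the ten-membered ring, which can hold only the isomer with C4 cis to C7. The step needs regioselectivity (C12, not C6, must become the carbonyl), which silicon at C12 secures, and chemoselectivity, which rests on the enol ether being stored as the C1 ketal, the methacrylate and acetate being electron-poor, and the C10 oxygen being silylated.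

Step 25
Reactants: 32 C1 methyl ketal of the 10-O-trimethylsilyl target
Product: 33 10-O-trimethylsilyl ether of the target (C1=C2 enol ether formed)
Conditions: Me3SiOTf, i-Pr2NEt, CH2Cl2, −20 °C to 0 °C
Reagents that add atoms: none
Why: Silyl triflate-promoted conversion of a ketal into an enol ether: silylation of the methoxy oxygen expels methoxytrimethylsilane, and the amine removes a proton from C2, the only carbon next to the oxocarbenium centre that carries hydrogen.

Step 26
Reactants: 33 10-O-trimethylsilyl ether of the target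
Product: 34 CNP0394509.2 (target)
Conditions: Bu4NF, AcOH (1:1), THF, 0 °C
Reagents that add atoms: none
Why: Acetic acid-buffered fluoride cleaves the tertiary trimethylsilyl ether without touching the two esters, the ylidene butenolide or the enol ether.

**Compound list**

1 | (S)-linalool | C=C[C@@](C)(O)CCC=C(C)C | starting material
2 | (4S)-4-methylhex-5-ene-1,4-diol | C=C[C@@](C)(O)CCCO | intermediate
3 | (4S)-4-hydroxy-4-methylhex-5-enyl pivalate | C=C[C@@](C)(O)CCCOC(=O)C(C)(C)C | intermediate
4 | (4S)-4,5-dihydroxy-4-methylpentyl pivalate | OC[C@@](C)(O)CCCOC(=O)C(C)(C)C | intermediate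
5 | (4S)-4-hydroxy-4-methyl-5-(tosyloxy)pentyl pivalate | Cc1ccc(cc1)S(=O)(=O)OC[C@@](C)(O)CCCOC(=O)C(C)(C)C | intermediate (not isolated)
6 | 3-[(2S)-2-methyloxiran-2-yl]propyl pivalate | CC(C)(C)C(=O)OCCC[C@@]1(C)CO1 | intermediate
7 | diethyl furan-3,4-dicarboxylate | CCOC(=O)c1cocc1C(=O)OCC | starting material
8 | diethyl 2-(trimethylsilyl)furan-3,4-dicarboxylate | CCOC(=O)c1coc([Si](C)(C)C)c1C(=O)OCC | intermediate
9 | [2-(trimethylsilyl)furan-3,4-diyl]dimethanol | OCc1coc([Si](C)(C)C)c1CO | intermediate
10 | {4-[(triethylsilyloxy)methyl]-2-(trimethylsilyl)furan-3-yl}methanol | CC[Si](CC)(CC)OCc1coc([Si](C)(C)C)c1CO | intermediate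
11 | 3-[(tert-butyldimethylsilyloxy)methyl]-4-[(triethylsilyloxy)methyl]-2-(trimethylsilyl)furan | CC[Si](CC)(CC)OCc1coc([Si](C)(C)C)c1CO[Si](C)(C)C(C)(C)C | intermediate
12 | (4S)-5-furyl-4-hydroxy-4-methylpentyl pivalate | CC(C)(C)C(=O)OCCC[C@](C)(O)Cc1oc([Si](C)(C)C)c(CO[Si](C)(C)C(C)(C)C)c1CO[Si](CC)(CC)CC | intermediate
13 | (4S)-5-furyl-4-methylpentane-1,4-diol | OCCC[C@](C)(O)Cc1oc([Si](C)(C)C)c(CO[Si](C)(C)C(C)(C)C)c1CO[Si](CC)(CC)CC | intermediate
14 | (5S)-5-(furylmethyl)-5-methyloxolan-2-ol (anomers) | OC1CC[C@@](C)(Cc2oc([Si](C)(C)C)c(CO[Si](C)(C)C(C)(C)C)c2CO[Si](CC)(CC)CC)O1 | intermediate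
15 | (2S)-2-(furylmethyl)-2-methyl-2,3-dihydrofuran | C1=CC[C@@](C)(Cc2oc([Si](C)(C)C)c(CO[Si](C)(C)C(C)(C)C)c2CO[Si](CC)(CC)CC)O1 | intermediate
16 | N-methoxy-N-methylacetamide | CC(=O)N(C)OC | starting material
17 | 1-[(5S)-5-(furylmethyl)-5-methyl-4,5-dihydrofuran-2-yl]ethanone | CC(=O)C1=CC[C@@](C)(Cc2oc([Si](C)(C)C)c(CO[Si](C)(C)C(C)(C)C)c2CO[Si](CC)(CC)CC)O1 | intermediate
18 | C8 alcohol: 17 with the triethylsilyl ether replaced by OH | CC(=O)C1=CC[C@@](C)(Cc2oc([Si](C)(C)C)c(CO[Si](C)(C)C(C)(C)C)c2CO)O1 | intermediate
19 | keto aldehyde: 18 with CH2OH oxidised to CHO | CC(=O)C1=CC[C@@](C)(Cc2oc([Si](C)(C)C)c(CO[Si](C)(C)C(C)(C)C)c2C=O)O1 | intermediate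
20 | macrocyclic aldol; (4S); 8-hydroxy (both epimers); 10-oxo; C1=C2; 12-SiMe3; 13-OTBS | OC1CC(=O)C2=CC[C@@](C)(Cc3oc([Si](C)(C)C)c(CO[Si](C)(C)C(C)(C)C)c31)O2 | intermediate
21 | (4S,10R)-8,10-diol; C1=C2; 12-SiMe3; 13-OTBS; both C8 epimers | OC1C[C@@](C)(O)C2=CC[C@@](C)(Cc3oc([Si](C)(C)C)c(CO[Si](C)(C)C(C)(C)C)c31)O2 | intermediate
22 | (4S,10R)-10-hydroxy-8-ketone; C1=C2; 12-SiMe3; 13-OTBS | O=C1C[C@@](C)(O)C2=CC[C@@](C)(Cc3oc([Si](C)(C)C)c(CO[Si](C)(C)C(C)(C)C)c31)O2 | intermediate
23 | (1R,4S,10R)-1-methoxy ketal; 8-oxo; 10-OH; 13-OH; 12-SiMe3 | O=C1C[C@@](C)(O)[C@@]2(OC)CC[C@@](C)(Cc3oc([Si](C)(C)C)c(CO)c31)O2 | intermediate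
24 | 13-acetate of 23 | O=C1C[C@@](C)(O)[C@@]2(OC)CC[C@@](C)(Cc3oc([Si](C)(C)C)c(COC(C)=O)c31)O2 | intermediate
25 | (1R,4S,8S,10R)-8,10-syn-diol; 1-OMe; 13-OAc; 12-SiMe3 | O[C@H]1C[C@@](C)(O)[C@@]2(OC)CC[C@@](C)(Cc3oc([Si](C)(C)C)c(COC(C)=O)c31)O2 | intermediate
26 | 8-methacrylate of 25 | C=C(C)C(=O)O[C@H]1C[C@@](C)(O)[C@@]2(OC)CC[C@@](C)(Cc3oc([Si](C)(C)C)c(COC(C)=O)c31)O2 | intermediate
27 | 10-O-trimethylsilyl ether of 26 (key-step precursor) | C=C(C)C(=O)O[C@H]1C[C@@](C)(O[Si](C)(C)C)[C@@]2(OC)CC[C@@](C)(Cc3oc([Si](C)(C)C)c(COC(C)=O)c31)O2 | intermediate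
28 | C6,C12-endoperoxide of 27 (C6 and C12 undefined) | C=C(C)C(=O)O[C@H]1C[C@@](C)(O[Si](C)(C)C)[C@@]2(OC)CC[C@@](C)(CC34OC(OO3)([Si](C)(C)C)C(COC(C)=O)=C41)O2 | intermediate (not isolated)
29 | trimethylsilyl (Z)-4-oxo-2-enoate (C6 ketone, C12 silyl ester) | C=C(C)C(=O)O[C@H]1C[C@@](C)(O[Si](C)(C)C)[C@@]2(OC)CC[C@@](C)(CC(=O)/C1=C(COC(C)=O)\C(=O)O[Si](C)(C)C)O2 | intermediate (not isolated)
30 | C6-hydroxybutenolide (C6 undefined) | C=C(C)C(=O)O[C@H]1C[C@@](C)(O[Si](C)(C)C)[C@@]2(OC)CC[C@@](C)(CC3(O)OC(=O)C(COC(C)=O)=C31)O2 | intermediate (not isolated)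
31 | C6-acetoxybutenolide (C6 undefined) | C=C(C)C(=O)O[C@H]1C[C@@](C)(O[Si](C)(C)C)[C@@]2(OC)CC[C@@](C)(CC3(OC(C)=O)OC(=O)C(COC(C)=O)=C31)O2 | intermediate (not isolated)
32 | C1 methyl ketal of the 10-O-trimethylsilyl target (key-step product) | C=C(C)C(=O)O[C@H]1C[C@@](C)(O[Si](C)(C)C)[C@@]2(OC)CC[C@@](C)(/C=C3/OC(=O)C(COC(C)=O)=C31)O2 | intermediate
33 | 10-O-trimethylsilyl ether of the target | C=C(C)C(=O)O[C@H]1C[C@@](C)(O[Si](C)(C)C)C2=CC[C@@](C)(/C=C3/OC(=O)C(COC(C)=O)=C31)O2 | intermediate
34 | CNP0394509.2; (4S,8S,10R) | C=C(C)C(=O)O[C@H]1C[C@@](C)(O)C2=CC[C@@](C)(/C=C3/OC(=O)C(COC(C)=O)=C31)O2 | target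

**Step count**

Total: 26 steps. Longest linear sequence: 22 steps (steps 5–8 and 9–26 from 7; the branch from 1, steps 1–4 and 9–26, is equally long).

**Steps most likely to fail**

Step 16 (macro-aldol). Ring closure may lose to intermolecular aldol addition, or the strained aldolate may revert by retro-aldol cleavage before or during the quench. The fallback sets out from 15. Lithiation as in step 13 and quenching with 2-chloro-N-methoxy-N-methylacetamide should give chloromethyl ketone F1. Methanolysis with PPTS as in step 14 gives alcohol F2, and MnO2 as in step 15 gives aldehyde F3. Slow addition of F3 to SmI2 in THF at −78 °C (samarium Reformatsky-type cyclisation, a standard way to medium rings) generates the enolate reductively and only at C9, and holds the product as a samarium chelate that does not revert. Aqueous work-up returns to 20.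

Step 17 (methyl addition). Facial selectivity at C10 may be poor or reversed, and the magnesium aldolate may open by retro-aldol reaction.

Step 25 (ketal to enol ether). Ionisation of the ketal may be slow beside the electron-withdrawing C10 silyloxy group, and the Lewis acid may degrade the product before elimination is complete. The fallback sets out from 32. PPTS in wet acetone exchanges methoxy for hydroxy and removes the C10 silyl group to give hemiketal diol F4. MsCl and Et3N at −40 °C to 0 °C, as in step 12, activate the more acidic anomeric hydroxyl and eliminate toward C2, which gives 34 directly.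

**Further compounds**

F1 | step 16 | chloromethyl ketone: 17 with ClCH2C(=O) in place of acetyl | ClCC(=O)C1=CC[C@@](C)(Cc2oc([Si](C)(C)C)c(CO[Si](C)(C)C(C)(C)C)c2CO[Si](CC)(CC)CC)O1
F2 | step 16 | alcohol: F1 with the triethylsilyl ether replaced by OH | ClCC(=O)C1=CC[C@@](C)(Cc2oc([Si](C)(C)C)c(CO[Si](C)(C)C(C)(C)C)c2CO)O1
F3 | step 16 | aldehyde: F2 with CH2OH oxidised to CHO | ClCC(=O)C1=CC[C@@](C)(Cc2oc([Si](C)(C)C)c(CO[Si](C)(C)C(C)(C)C)c2C=O)O1
F4 | step 25 | hemiketal diol: 32 with 1-OH and 10-OH | C=C(C)C(=O)O[C@H]1C[C@@](C)(O)[C@@]2(O)CC[C@@](C)(/C=C3/OC(=O)C(COC(C)=O)=C31)O2
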